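**Numbering used throughout:** compounds 1–18 as defined in the steps and the compound list; 18 is the target, 15 and 17 are the precursor and the product of the key step.

## Analysis of the target

The target is a 2-arylbenzofuran: a furan ring (O1, C2, C3, C3a, C7a) fused to a benzo ring (ring B, C3a to C7a) and joined through C2 to C1' of a resorcinol ring A (C1' to C6'). It carries hydroxyl groups at C6, C3' and C5', 3-methylbut-2-enyl (prenyl) groups at C7, C2' and C6', and hydrogen at C3, C4, C5 and C4'. There is no stereocenter, and each side-chain alkene ends in two identical methyl groups, so neither configuration nor alkene geometry has to be controlled. The sensitive features are the three electron-rich phenols, which oxidise easily, and the three prenyl groups, each ortho to a phenol, which Brønsted or Lewis acid would close to 2,2-dimethylchromans. The real difficulty is regiochemical: each carbon substituent sits at the more crowded ortho position of its phenol (C7 and not C5; C2' and C6' and not C4'). In addition C1' is flanked by two prenyl groups, so the C2–C1' bond is hard to make once they are present. The strategy rests on one recurring unit, an aryl–CH2–CH=C(CH3)2 chain on a carbon ortho to a phenolic oxygen (C7 next to O–C6, C2' next to O–C3', C6' next to O–C5'): each such chain can come from an aryl–CH2–CH=CH2 group by exchange of the alkene terminus, and each allyl group from an aryl allyl ether by a [3,3] shift.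

## Retrosynthetic reasoning

**18 from 17.** The three phenols are masked as acetates until the end. Only the three O–acyl bonds are cut, and the forward step is a mild base-mediated methanolysis that leaves the prenyl alkenes and the benzofuran alone.

**17 from 15 and 16.** The three CH=C(CH3)2 double bonds are cut, which leads back to the triallyl triacetate 15 and three equivalents of the olefin partner 16. The cut is made here rather than at the aryl–CH2 bonds because direct C-prenylation of phenols is unselective and a sigmatropic shift of prenyl ethers gives the reversed chain. A terminal alkene can be exchanged cleanly for the isopropylidene end. One operation converts all three chains and brings the acid-sensitive trisubstituted alkenes in only at the last C–C bond-forming step. The forward reaction has to achieve threefold conversion without migration of the double bonds.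

**15 from 14.** Acetylation of the triphenol 14. The acetates remove the acidic OH groups before the ruthenium step and are the groups removed in the final step.

**14 from 12.** The C4'–H bond is traced back to a C4'–Br bond. The bromine in 12 has only one task, to occupy the position between the two ring A oxygens. Deprotonation of the three phenols, bromine–lithium exchange to 13 and protonation remove it.

**12 from 11.** The three aryl–CH2 bonds at C7, C2' and C6' are cut and the allyl groups returned to the neighbouring oxygens, giving the tris(allyl ether) 11. Three aromatic Claisen rearrangements make all three bonds in one thermal step. On ring A the bromine leaves C2' and C6' as the only open ortho positions. On ring B the shift should prefer C7, across the C6–C7 bond with the higher double-bond character.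

**11 from 9 and 5.** The furan ring is opened at C2=C3 and O1–C2, giving the phosphonium salt 9 and the acid chloride 5. The forward reaction is O-acylation to 10 followed by an intramolecular Wittig reaction on the ester carbonyl. It is done at this stage because C1' has no ortho substituents yet, so the carbonyl is unhindered. The allyl ethers needed for the Claisen step are already in both partners, so no separate protection and deprotection of the three phenols is needed.

**9 from 8, 7 and 6.** The phosphonium salt 9 comes from the benzylic alcohol 8, which comes by reduction from the aldehyde 7. Aldehyde 7 is the 4-O-allyl ether of 6, made with one equivalent of 2. The hydrogen-bonded 2-hydroxyl of 6 stays free and later becomes O1.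

**5 from 4, 3 and 1.** The acid chloride 5 comes from the acid 4, the saponification product of the methyl ester 3. Ester 3 is made by double O-allylation of the commercial methyl ester 1 with two equivalents of 2. The carboxyl group of 1 is already blocked as its methyl ester, so only the two equivalent phenols are alkylated and no selectivity question arises.

## Alternatives that were turned down

**Alternative 1:** The benzo ring of the benzofuran is cut at C3a–C4, C4–C5 and C6–C7. This leads to the furan A2, an α-prenylated furylacetyl chloride that already carries the diprenylated ring A as its dimethyl ether, and to the silyloxyalkyne A3. In the forward step an amine base turns A2 into its ketene, which adds A3 in a [2+2] sense. The cyclobutenone then opens (4π) and closes onto furan C3 (6π) to give the phenol A1.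
- For: the oxygen at C6 and the prenyl group at C7 are fixed by the connectivity of the partners. The C5-versus-C7 question, which the chosen route answers only by a sigmatropic preference, does not arise. On this point Alternative 1 is the stronger plan, and it is convergent.
- Against: A1 has a hydroxyl at C4 that the target lacks, which costs a sulfonylation and a reduction.
- Against: ring A arrives as two methyl ethers. Cleaving them needs strong Lewis acids or hot nucleophiles next to prenyl groups ortho to the phenols being released, the classical set-up for chroman formation.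
- Against: A2 still has to be made, including the crowded bond between the furan and the di-ortho-substituted ring A, and it carries prenyl alkenes through the whole sequence.
- Comparison: the chosen strategy introduces every prenyl alkene in its last C–C bond-forming step and ends with a methanolysis.

**Alternative 2:** The C2=C3 bond is cut, leading to the O-aroyl salicylaldehyde A5. In the forward step low-valent titanium, generated from TiCl3 and zinc dust, couples the aldehyde carbon reductively with the ester carbonyl carbon and removes both oxygens, closing the furan ring to A4.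
- For: this is the shortest assembly of the core, one esterification and one ring closure from two fully prenylated halves, with all regiochemistry settled in the fragments. In convergence it is stronger than the chosen route.
- Against: the ester carbonyl of A5 sits between two ortho prenyl groups and its phenol partner is flanked on both sides. Both making the ester and attacking its carbonyl in a ketyl-type coupling are sterically disfavoured, and pinacol-type coupling of the aldehyde would compete.
- Against: A4 is a trimethyl ether, so the deprotection problem of Alternative 1 returns threefold.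
- Against: each prenylated half needs its own regioselective synthesis.
- Comparison: the chosen route closes the furan ring by a Wittig reaction before any ortho substituent is in place and uses protecting groups that leave under mild base.

**Alternative 3:** Ring A is cut at C1'–C6', leading to the open-chain triketone A7. In the forward step base forms the enolate at the terminal methylene C6', which attacks the aroyl carbonyl C1'. Loss of water aromatises the ring to give A6.
- For: the plan is biomimetic. Ring A is formed with both prenyl groups and both free phenols, and the crowded C2–C1' bond starts as an unhindered ketone. On these two points it is stronger than the chosen route.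
- Against: C6' is the least acidic α-position of A7, since C2' and C4' each lie between two carbonyls, so the required enolate needs polyanion conditions.
- Against: 1,3,5-triketones close easily through oxygen to 4-pyranones.
- Against: A7 needs a long linear build-up by Claisen-type acylations of prenylated diketone fragments.
- Against: the acetal on O–C6 of A6 must be removed with acid, next to prenyl groups ortho to free phenols.
- Comparison: the chosen strategy relies on aromatic substitution patterns that are predictable and on a base-only end game.

Key step: step 11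

Assumption: the 6-allyloxy group of 11 is taken to migrate mainly to C7, across the more double-bond-like C6–C7 bond of the benzofuran; the fallback to step 8 covers the opposite outcome.

## Route

**Step 1**
Reactants: 1 bromo ester methyl 4-bromo-3,5-dihydroxybenzoate; 2 allyl bromide
Product: 3 bis(allyl ether) methyl 4-bromo-3,5-bis(prop-2-enyloxy)benzoate
Conditions: K2CO3 (3 equiv), 2 (2.5 equiv), DMF, 60 °C
Reagents that add atoms: allyl bromide (second equivalent), C=CCBr
Why: Twofold Williamson alkylation of the two equivalent phenoxides, one equivalent of 2 per oxygen; the methyl ester and the aryl bromide are inert to K2CO3 in DMF, so exhaustive allylation leaves no selectivity question.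

**Step 2**
Reactants: 3 bis(allyl ether) methyl 4-bromo-3,5-bis(prop-2-enyloxy)benzoate
Product: 4 acid 4-bromo-3,5-bis(prop-2-enyloxy)benzoic acid
Conditions: LiOH, THF–H2O, 50 °C; then 1 M HCl
Reagents that add atoms: lithium hydroxide, [Li+].[OH-]
Why: Saponification of the methyl ester by acyl–oxygen cleavage; aryl allyl ethers and the aryl bromide do not react with hydroxide.

**Step 3**
Reactants: 4 acid 4-bromo-3,5-bis(prop-2-enyloxy)benzoic acid
Product: 5 acid chloride 4-bromo-3,5-bis(prop-2-enyloxy)benzoyl chloride
Conditions: (COCl)2, DMF (cat.), CH2Cl2, 0 °C → rt; used crude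
Reagents that add atoms: oxalyl chloride, ClC(=O)C(=O)Cl
Why: Acid chloride formation through a catalytic chloroiminium species; the by-products are gases and the allyl ethers are untouched.

**Step 4**
Reactants: 6 aldehyde 2,4-dihydroxybenzaldehyde; 2 allyl bromide
Product: 7 allyl ether 2-hydroxy-4-(prop-2-enyloxy)benzaldehyde
Conditions: KHCO3, 2 (1.05 equiv), KI (cat.), MeCN, 60 °C
Reagents that add atoms: none
Why: Regioselective Williamson etherification; the 2-hydroxyl is held in a hydrogen bond to the formyl group and is the weaker nucleophile, so the weak base should alkylate only the 4-hydroxyl.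

**Step 5**
Reactants: 7 allyl ether 2-hydroxy-4-(prop-2-enyloxy)benzaldehyde
Product: 8 benzylic alcohol 2-(hydroxymethyl)-5-(prop-2-enyloxy)phenol
Conditions: NaBH4, MeOH–THF, 0 °C
Reagents that add atoms: none
Why: Hydride reduction of the aldehyde; the allyl ether is not affected, and a neutral work-up protects the acid-sensitive ortho-hydroxybenzyl alcohol.

**Step 6**
Reactants: 8 benzylic alcohol 2-(hydroxymethyl)-5-(prop-2-enyloxy)phenol
Product: 9 [2-hydroxy-4-(prop-2-enyloxy)benzyl]triphenylphosphonium bromide
Conditions: PPh3·HBr, MeCN, reflux
Reagents that add atoms: triphenylphosphine hydrobromide, [Br-].c1ccc(cc1)[PH+](c1ccccc1)c1ccccc1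
Why: Acid-promoted ionisation of the ortho-hydroxybenzylic alcohol and capture of the benzylic electrophile by triphenylphosphine, the standard route to 2-hydroxybenzyl phosphonium salts; the salt should crystallise from the medium.

**Step 7**
Reactants: 9 [2-hydroxy-4-(prop-2-enyloxy)benzyl]triphenylphosphonium bromide; 5 acid chloride 4-bromo-3,5-bis(prop-2-enyloxy)benzoyl chloride
Product: 11 tris(allyl ether) 2-[4-bromo-3,5-bis(prop-2-enyloxy)phenyl]-6-(prop-2-enyloxy)-1-benzofuran, via O-aroyl phosphonium bromide 10 (not isolated)
Conditions: Et3N, toluene, rt → reflux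
Reagents that add atoms: none
Why: O-acylation of the phenol at room temperature, then ylide formation and intramolecular Wittig olefination of the ester carbonyl close the five-membered ring and give the aromatic furan with loss of triphenylphosphine oxide. Acylating before heating keeps the acid chloride away from the ylide carbon, and the aroyl carbon has no ortho substituent at this stage.

**Step 8**
Reactants: 11 tris(allyl ether) 2-[4-bromo-3,5-bis(prop-2-enyloxy)phenyl]-6-(prop-2-enyloxy)-1-benzofuran
Product: 12 bromo triphenol 2-[4-bromo-3,5-dihydroxy-2,6-bis(prop-2-enyl)phenyl]-7-(prop-2-enyl)-1-benzofuran-6-ol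
Conditions: PhNEt2, 200 °C, sealed tube, Ar
Reagents that add atoms: none
Why: Three aromatic Claisen [3,3] rearrangements, each followed by tautomerisation. On ring A the bromine at C4' leaves C2' and C6' as the only ortho positions that can rearomatise, and on ring B the shift should go to C7 across the more double-bond-like C6–C7 bond. The amine solvent suppresses acid-catalysed cyclisation of the ortho-allylphenols.

**Step 9**
Reactants: 12 bromo triphenol 2-[4-bromo-3,5-dihydroxy-2,6-bis(prop-2-enyl)phenyl]-7-(prop-2-enyl)-1-benzofuran-6-ol
Product: 14 triallyl triphenol 2-[3,5-dihydroxy-2,6-bis(prop-2-enyl)phenyl]-7-(prop-2-enyl)-1-benzofuran-6-ol, via tetralithiated aryllithium 13 (not isolated)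
Conditions: MeLi (3 equiv), THF, −78 °C; t-BuLi (2.2 equiv), −78 °C; AcOH in THF, −78 °C → rt
Reagents that add atoms: none
Why: Deprotonation of the three phenols, then bromine–lithium exchange in which the second equivalent of t-BuLi destroys the tert-butyl bromide formed, then protonation. An aryllithium quenched early by a remaining OH gives the same product, and terminal alkenes are inert to alkyllithiums at −78 °C.

**Step 10**
Reactants: 14 triallyl triphenol 2-[3,5-dihydroxy-2,6-bis(prop-2-enyl)phenyl]-7-(prop-2-enyl)-1-benzofuran-6-ol
Product: 15 triallyl triacetate 2-[3,5-diacetoxy-2,6-bis(prop-2-enyl)phenyl]-7-(prop-2-enyl)-1-benzofuran-6-yl acetate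
Conditions: Ac2O (4 equiv), pyridine, DMAP (cat.), CH2Cl2, 0 °C → rt
Reagents that add atoms: acetic anhydride, CC(=O)OC(C)=O
Why: Nucleophile-catalysed O-acylation of the three phenols; it removes the acidic OH groups before the ruthenium step and makes the rings less prone to oxidation.

**Step 11 (key step)**
Reactants: 15 triallyl triacetate 2-[3,5-diacetoxy-2,6-bis(prop-2-enyl)phenyl]-7-(prop-2-enyl)-1-benzofuran-6-yl acetate; 16 olefin partner 2-methylbut-2-ene
Product: 17 triprenyl triacetate 2-[3,5-diacetoxy-2,6-bis(3-methylbut-2-enyl)phenyl]-7-(3-methylbut-2-enyl)-1-benzofuran-6-yl acetate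
Conditions: second-generation Grubbs catalyst RuCl2(=CHPh)(H2IMes)(PCy3) (10–15 mol %), 16 as solvent in large excess (CH2Cl2 co-solvent if needed), 40 °C, sealed tube
Reagents that add atoms: 2-methylbut-2-ene (second and third equivalents), CC=C(C)C
Why: Olefin cross-metathesis: loss of PCy3 from the precatalyst gives a 14-electron ruthenium alkylidene that adds each terminal allyl alkene of 15 in a [2+2] sense to a ruthenacyclobutane, and cycloreversion followed by a second cycle with 16 delivers the isopropylidene unit to the former CH carbon and releases propene. Each of the three chains consumes one molecule of 16, so three equivalents of 16 are built in and three of propene are released per molecule of 15. The closest known reaction type is the conversion of allylarenes and O-protected ortho-allylphenols into prenylarenes with this catalyst in neat 2-methylbut-2-ene. No ring closes and no stereocenter forms, and because the new alkene carbon carries two methyl groups there is no alkene geometry to control. The step needs threefold conversion, cross- over self-metathesis, isopropylidene over ethylidene transfer and no migration of the allyl double bonds. With the olefin partner as solvent, homodimers and a ten-membered ring closure between the C7 and C2' chains should not compete, and closure between the C2' and C6' chains would require an impossibly strained meta-bridged seven-membered ring. A but-2-enyl terminus formed by ethylidene transfer is still a reactive 1,2-disubstituted alkene and is carried on, whereas the trisubstituted prenyl alkene does not re-enter the cycle, so material should collect in 17 while propene passes into the headspace. The acetates keep the phenols from binding ruthenium and from promoting hydride formation and double-bond migration, and the allyl groups of ring A, although flanked by substituents, react at their unhindered terminal CH2.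

**Step 12**
Reactants: 17 triprenyl triacetate 2-[3,5-diacetoxy-2,6-bis(3-methylbut-2-enyl)phenyl]-7-(3-methylbut-2-enyl)-1-benzofuran-6-yl acetate
Product: 18 target 2-[3,5-dihydroxy-2,6-bis(3-methylbut-2-enyl)phenyl]-7-(3-methylbut-2-enyl)-1-benzofuran-6-ol
Conditions: K2CO3 (3.5 equiv), degassed MeOH, 0 °C → rt; aq NH4Cl
Reagents that add atoms: none
Why: Base-mediated methanolysis (transesterification) of the three aryl acetates; the mild base does not touch the prenyl groups or the benzofuran, and exclusion of air protects the electron-rich triphenol.

## Compound list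

1 | methyl 4-bromo-3,5-dihydroxybenzoate | COC(=O)c1cc(O)c(Br)c(O)c1 | starting material
2 | allyl bromide (3-bromoprop-1-ene) | C=CCBr | starting material
3 | methyl 4-bromo-3,5-bis(prop-2-enyloxy)benzoate | COC(=O)c1cc(OCC=C)c(Br)c(OCC=C)c1 | intermediate
4 | 4-bromo-3,5-bis(prop-2-enyloxy)benzoic acid | OC(=O)c1cc(OCC=C)c(Br)c(OCC=C)c1 | intermediate
5 | 4-bromo-3,5-bis(prop-2-enyloxy)benzoyl chloride | ClC(=O)c1cc(OCC=C)c(Br)c(OCC=C)c1 | intermediate
6 | 2,4-dihydroxybenzaldehyde | O=Cc1ccc(O)cc1O | starting material
7 | 2-hydroxy-4-(prop-2-enyloxy)benzaldehyde | O=Cc1ccc(OCC=C)cc1O | intermediate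
8 | 2-(hydroxymethyl)-5-(prop-2-enyloxy)phenol | OCc1ccc(OCC=C)cc1O | intermediate
9 | [2-hydroxy-4-(prop-2-enyloxy)benzyl]triphenylphosphonium bromide | [Br-].Oc1cc(OCC=C)ccc1C[P+](c1ccccc1)(c1ccccc1)c1ccccc1 | intermediate
10 | {2-[4-bromo-3,5-bis(prop-2-enyloxy)benzoyloxy]-4-(prop-2-enyloxy)benzyl}triphenylphosphonium bromide | [Br-].C=CCOc1ccc(C[P+](c2ccccc2)(c2ccccc2)c2ccccc2)c(OC(=O)c2cc(OCC=C)c(Br)c(OCC=C)c2)c1 | intermediate (not isolated)
11 | 2-[4-bromo-3,5-bis(prop-2-enyloxy)phenyl]-6-(prop-2-enyloxy)-1-benzofuran | C=CCOc1ccc2cc(-c3cc(OCC=C)c(Br)c(OCC=C)c3)oc2c1 | intermediate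
12 | 2-[4-bromo-3,5-dihydroxy-2,6-bis(prop-2-enyl)phenyl]-7-(prop-2-enyl)-1-benzofuran-6-ol | C=CCc1c(O)ccc2cc(-c3c(CC=C)c(O)c(Br)c(O)c3CC=C)oc12 | intermediate
13 | trilithium 2-[4-lithio-3,5-dioxido-2,6-bis(prop-2-enyl)phenyl]-7-(prop-2-enyl)-1-benzofuran-6-olate | [Li]c1c(O[Li])c(CC=C)c(-c2cc3ccc(O[Li])c(CC=C)c3o2)c(CC=C)c1O[Li] | intermediate (not isolated)
14 | 2-[3,5-dihydroxy-2,6-bis(prop-2-enyl)phenyl]-7-(prop-2-enyl)-1-benzofuran-6-ol | C=CCc1c(O)ccc2cc(-c3c(CC=C)c(O)cc(O)c3CC=C)oc12 | intermediate
15 | 2-[3,5-diacetoxy-2,6-bis(prop-2-enyl)phenyl]-7-(prop-2-enyl)-1-benzofuran-6-yl acetate | CC(=O)Oc1cc(OC(C)=O)c(CC=C)c(-c2cc3ccc(OC(C)=O)c(CC=C)c3o2)c1CC=C | intermediate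
16 | 2-methylbut-2-ene | CC=C(C)C | starting material
17 | 2-[3,5-diacetoxy-2,6-bis(3-methylbut-2-enyl)phenyl]-7-(3-methylbut-2-enyl)-1-benzofuran-6-yl acetate | CC(=O)Oc1cc(OC(C)=O)c(CC=C(C)C)c(-c2cc3ccc(OC(C)=O)c(CC=C(C)C)c3o2)c1CC=C(C)C | intermediate
18 | 2-[3,5-dihydroxy-2,6-bis(3-methylbut-2-enyl)phenyl]-7-(3-methylbut-2-enyl)-1-benzofuran-6-ol | CC(C)=CCc1c(O)cc(O)c(CC=C(C)C)c1-c1cc2ccc(O)c(CC=C(C)C)c2o1 | target

## Step count and uncertain steps

Total step count: 12. Longest linear sequence: 9 steps (steps 1–3 or steps 4–6, followed by steps 7–12).

**Step 11 (key step).**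
- Risk: exchange may stop short at one or both of the crowded ring A allyl groups. Ethylidene instead of isopropylidene may be transferred, leaving but-2-enyl ends. Ruthenium hydride from catalyst decay may move a double bond into conjugation with the ring, after which metathesis shortens the chain. Three independent events on one molecule multiply any inefficiency.
- Fallback: from 14 to 18 by the classical cleavage–olefination sequence. Silylation of 14 with tert-butyldimethylsilyl chloride and imidazole in DMF gives 2-[3,5-bis(tert-butyldimethylsilyloxy)-2,6-bis(prop-2-enyl)phenyl]-6-(tert-butyldimethylsilyloxy)-7-(prop-2-enyl)-1-benzofuran F1. Lemieux–Johnson cleavage of the three terminal alkenes (OsO4 cat., NaIO4, 2,6-lutidine, dioxane–water) gives the tris(arylacetaldehyde) F2; the aromatic furan double bond reacts far more slowly than a terminal alkene. Wittig olefination with the ylide from isopropyltriphenylphosphonium iodide and n-BuLi in THF at −78 °C gives the tris(silyl ether) of the target F3. Bu4NF buffered with AcOH in THF then gives 18.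

**Step 8.**
- Risk: the allyl group on O–C6 may leak to C5 instead of C7, because both ortho positions of ring B are free and only bond fixation distinguishes them. Prolonged heating could also cost the bromine or cyclise the ortho-allylphenols.
- Fallback: from 7 to 12, settling the ring B allyl group before the benzofuran exists. Heating 7 in PhNEt2 at about 200 °C should move the allyl group to the carbon between the two oxygens, since the hydrogen-bonded formyl phenol fixes the double bond on that side, giving 3-allyl-2,4-dihydroxybenzaldehyde F4. NaBH4 reduction gives 2-allyl-4-(hydroxymethyl)benzene-1,3-diol F5, and PPh3·HBr gives (3-allyl-2,4-dihydroxybenzyl)triphenylphosphonium bromide F6. Two equivalents of 5 with Et3N in toluene acylate both phenols to the bis(aroyl) phosphonium bromide F7, which is not isolated and closes on heating to 7-allyl-2-[4-bromo-3,5-bis(prop-2-enyloxy)phenyl]-1-benzofuran-6-yl 4-bromo-3,5-bis(prop-2-enyloxy)benzoate F8. LiOH cleaves the unhindered aryl ester to 7-allyl-2-[4-bromo-3,5-bis(prop-2-enyloxy)phenyl]-1-benzofuran-6-ol F9 and returns acid 4. The remaining double Claisen rearrangement on ring A, which has no regiochemical choice, gives 12.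

**Step 9.**
- Risk: the trilithium triphenoxide may aggregate or precipitate in THF at −78 °C and leave the halogen–metal exchange incomplete. Excess alkyllithium may deprotonate a doubly activated aryl–CH2–allyl position, which after protonation moves the double bond into conjugation.
- Fallback: from 12 to 15, removing the bromine by a radical chain instead of an organolithium. Acetylation of 12 (Ac2O, pyridine, DMAP cat.) gives 2-[3,5-diacetoxy-4-bromo-2,6-bis(prop-2-enyl)phenyl]-7-(prop-2-enyl)-1-benzofuran-6-yl acetate F10. Reduction with Bu3SnH and AIBN in toluene at 90 °C replaces bromine by hydrogen. The aryl radical has no alkene within reach for cyclisation, since both ring A allyl groups are meta to it, and 15 results.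

## Further compounds

F1 | step 11 | 2-[3,5-bis(tert-butyldimethylsilyloxy)-2,6-bis(prop-2-enyl)phenyl]-6-(tert-butyldimethylsilyloxy)-7-(prop-2-enyl)-1-benzofuran | C=CCc1c(O[Si](C)(C)C(C)(C)C)ccc2cc(-c3c(CC=C)c(O[Si](C)(C)C(C)(C)C)cc(O[Si](C)(C)C(C)(C)C)c3CC=C)oc12
F2 | step 11 | 2,2'-{4,6-bis(tert-butyldimethylsilyloxy)-2-[6-(tert-butyldimethylsilyloxy)-7-(2-oxoethyl)-1-benzofuran-2-yl]-1,3-phenylene}diacetaldehyde | O=CCc1c(O[Si](C)(C)C(C)(C)C)ccc2cc(-c3c(CC=O)c(O[Si](C)(C)C(C)(C)C)cc(O[Si](C)(C)C(C)(C)C)c3CC=O)oc12
F3 | step 11 | 2-[3,5-bis(tert-butyldimethylsilyloxy)-2,6-bis(3-methylbut-2-enyl)phenyl]-6-(tert-butyldimethylsilyloxy)-7-(3-methylbut-2-enyl)-1-benzofuran | CC(C)=CCc1c(O[Si](C)(C)C(C)(C)C)ccc2cc(-c3c(CC=C(C)C)c(O[Si](C)(C)C(C)(C)C)cc(O[Si](C)(C)C(C)(C)C)c3CC=C(C)C)oc12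
F4 | step 8 | 3-allyl-2,4-dihydroxybenzaldehyde | O=Cc1ccc(O)c(CC=C)c1O
F5 | step 8 | 2-allyl-4-(hydroxymethyl)benzene-1,3-diol | OCc1ccc(O)c(CC=C)c1O
F6 | step 8 | (3-allyl-2,4-dihydroxybenzyl)triphenylphosphonium bromide | [Br-].Oc1ccc(C[P+](c2ccccc2)(c2ccccc2)c2ccccc2)c(O)c1CC=C
F7 | step 8 | {3-allyl-2,4-bis[4-bromo-3,5-bis(prop-2-enyloxy)benzoyloxy]benzyl}triphenylphosphonium bromide | [Br-].C=CCc1c(OC(=O)c2cc(OCC=C)c(Br)c(OCC=C)c2)ccc(C[P+](c2ccccc2)(c2ccccc2)c2ccccc2)c1OC(=O)c1cc(OCC=C)c(Br)c(OCC=C)c1
F8 | step 8 | 7-allyl-2-[4-bromo-3,5-bis(prop-2-enyloxy)phenyl]-1-benzofuran-6-yl 4-bromo-3,5-bis(prop-2-enyloxy)benzoate | C=CCc1c(OC(=O)c2cc(OCC=C)c(Br)c(OCC=C)c2)ccc2cc(-c3cc(OCC=C)c(Br)c(OCC=C)c3)oc12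
F9 | step 8 | 7-allyl-2-[4-bromo-3,5-bis(prop-2-enyloxy)phenyl]-1-benzofuran-6-ol | C=CCc1c(O)ccc2cc(-c3cc(OCC=C)c(Br)c(OCC=C)c3)oc12
F10 | step 9 | 2-[3,5-diacetoxy-4-bromo-2,6-bis(prop-2-enyl)phenyl]-7-(prop-2-enyl)-1-benzofuran-6-yl acetate | CC(=O)Oc1c(Br)c(OC(C)=O)c(CC=C)c(-c2cc3ccc(OC(C)=O)c(CC=C)c3o2)c1CC=C
A1 | alternative 1 | 2-[3,5-dimethoxy-2,6-bis(3-methylbut-2-enyl)phenyl]-7-(3-methylbut-2-enyl)-6-(triisopropylsilyloxy)-1-benzofuran-4-ol | COc1cc(OC)c(CC=C(C)C)c(-c2cc3c(O)cc(O[Si](C(C)C)(C(C)C)C(C)C)c(CC=C(C)C)c3o2)c1CC=C(C)C
A2 | alternative 1 | 2-{5-[3,5-dimethoxy-2,6-bis(3-methylbut-2-enyl)phenyl]furan-2-yl}-5-methylhex-4-enoyl chloride | COc1cc(OC)c(CC=C(C)C)c(-c2ccc(C(CC=C(C)C)C(Cl)=O)o2)c1CC=C(C)C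
A3 | alternative 1 | (ethynyloxy)triisopropylsilane | C#CO[Si](C(C)C)(C(C)C)C(C)C
A4 | alternative 2 | 2-[3,5-dimethoxy-2,6-bis(3-methylbut-2-enyl)phenyl]-6-methoxy-7-(3-methylbut-2-enyl)-1-benzofuran | COc1cc(OC)c(CC=C(C)C)c(-c2cc3ccc(OC)c(CC=C(C)C)c3o2)c1CC=C(C)C
A5 | alternative 2 | 6-formyl-3-methoxy-2-(3-methylbut-2-enyl)phenyl 3,5-dimethoxy-2,6-bis(3-methylbut-2-enyl)benzoate | COc1ccc(C=O)c(OC(=O)c2c(CC=C(C)C)c(OC)cc(OC)c2CC=C(C)C)c1CC=C(C)C
A6 | alternative 3 | 2-[3,5-dihydroxy-2,6-bis(3-methylbut-2-enyl)phenyl]-6-(methoxymethoxy)-7-(3-methylbut-2-enyl)-1-benzofuran | CC(C)=CCc1c(O)cc(O)c(CC=C(C)C)c1-c1cc2ccc(OCOC)c(CC=C(C)C)c2o1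
A7 | alternative 3 | 1-[6-(methoxymethoxy)-7-(3-methylbut-2-enyl)-1-benzofuran-2-yl]-9-methyl-2-(3-methylbut-2-enyl)dec-8-ene-1,3,5-trione | COCOc1ccc2cc(C(=O)C(CC=C(C)C)C(=O)CC(=O)CCC=C(C)C)oc2c1CC=C(C)C
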